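**Retrosynthetic overview** (atom numbers are the positions of the heavy atoms in the target SMILES)
1. The target is opened at O19–C20: desilylation of a C8=C20 3-acylbutenolide lets O19–H add to C20 (oxa-Michael), closing the 2-oxabicyclo[2.2.2]octane last.
2. The strategy rests on C21: it is α to the C26 ketone and, in the C8=C20 butenolide, γ to the lactone carbonyl C9. The cyclooctane (C2, C3, C4, C6, C8, C20, C21, C26) is therefore closed at C21–C26 by a vinylogous Dieckmann condensation of methyl ester 22.
3. 22 comes from tertiary α-ketol 15 and acyl Meldrum's acid 19 (acylketene esterification of O11, Knoevenagel condensation at C20); 19 carries C2 and C4 from desymmetrised meso-2,4-dimethylglutaric anhydride.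
4. 15 comes from a catalytic asymmetric Diels–Alder adduct of cyclopentenone and a 2-silyloxydiene, oxygenated by Rubottom oxidation (O16), enol triflate methylation (C18), hydroxyl-directed epoxidation with acid hydrolysis (O25, O19) and enolate hydroxylation (O11).
5. Ring order: cyclohexane fused to the cyclopentanone, then butenolide, then cyclooctane, then the oxa-bridge.

Key step: step 15

Assumption: the (R)-configured oxazaborolidinium salt is taken to give adduct 4; if the sense of induction is the opposite, its antipode is used in its place. The cinchona catalyst in step 12 is the one that gives hemiester 17 as drawn.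
Convention: "top face" is the face of the cyclohexane that carries H12 and H23 in 4 (later O11, O16, O25); "bottom face" carries C20, C22 and later O19.

**Route**

Step 1
Reactants: 1 3-methylbut-3-en-2-one
Product: 2 3-methyl-2-[(triisopropylsilyl)oxy]buta-1,3-diene
Conditions: TIPSOTf, Et3N, CH2Cl2, 0 °C
Reagents that add atoms: triisopropylsilyl triflate, CC(C)[Si](C(C)C)(C(C)C)OS(=O)(=O)C(F)(F)F
Why: Soft enolisation of the methyl ketone (silyl enol ether formation) can only occur at the methyl group and should give the cross-conjugated 2-silyloxydiene; no stereocentre is formed.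

Step 2
Reactants: 3 cyclopent-2-en-1-one; 2 3-methyl-2-[(triisopropylsilyl)oxy]buta-1,3-diene
Product: 4 (3aS,7aR)-6-methyl-5-[(triisopropylsilyl)oxy]-2,3,3a,4,7,7a-hexahydro-1H-inden-1-one (cis-fused)
Conditions: (R)-B-(o-tolyl)-diphenylprolinol oxazaborolidine·HNTf2 (20 mol%), CH2Cl2, −78 → −40 °C
Reagents that add atoms: none
Why: A cationic oxazaborolidine-catalysed enantioselective Diels–Alder reaction should join the CH2 terminus next to the silyloxy carbon to the enone β-carbon (silyloxy carbon para to C12); suprafacial addition makes the ring fusion cis (H12 and H23 on one face) and the catalyst shields one enone face to set the absolute configuration.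

Step 3
Reactants: 4 cis-fused silyl enol ether
Product: 6 cis-fused 6-methyl-6-[(triisopropylsilyl)oxy]hexahydroindane-1,5-dione with O16 on the top face, via silyloxy epoxide 5 (not isolated)
Conditions: mCPBA, NaHCO3, CH2Cl2, −20 → 0 °C
Reagents that add atoms: mCPBA, OOC(=O)c1cccc(Cl)c1
Why: Rubottom oxidation: the peracid should epoxidise the electron-rich enol ether from the convex top face, away from the cyclopentanone, and 1,4-silyl migration in the silyloxy epoxide then gives the C17 ketone with O16 on the top face of C14.

Step 4
Reactants: 6 α-silyloxy diketone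
Product: 7 C20 ethylene ketal of 6 (C17 ketone retained)
Conditions: ethylene glycol, p-TsOH (cat.), benzene, reflux, Dean–Stark
Reagents that add atoms: ethylene glycol, OCCO
Why: Acid-catalysed ketalisation should take the cyclopentanone C20 and leave the C17 ketone, which is flanked by the fully substituted silyloxy carbon C14, so that C20 is masked during the enolate chemistry at C17.

Step 5
Reactants: 7 ketal ketone
Product: 8 enol triflate (C17–OTf, C17=C24)
Conditions: KN(SiMe3)2, PhNTf2, THF, −78 °C
Reagents that add atoms: N-phenylbis(trifluoromethanesulfonimide), O=S(=O)(N(c1ccccc1)S(=O)(=O)C(F)(F)F)C(F)(F)F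
Why: Kinetic enolate O-triflation: C24 is the only enolisable position of the C17 ketone, so a single enol triflate should form.

Step 6
Reactants: 8 enol triflate
Product: 9 trisubstituted alkene (C18 methyl on C17, C17=C24) with O16 silyl ether and C20 ketal
Conditions: Fe(acac)3 (5 mol%), MeMgBr, THF/NMP, −20 °C
Reagents that add atoms: methylmagnesium bromide, C[Mg]Br
Why: An Fe-catalysed Kumada-type cross-coupling of the enol triflate with the methyl Grignard reagent should install C18 at low temperature without touching the ketal or the silyl ether.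

Step 7
Reactants: 9 silyl ether alkene
Product: 10 tertiary allylic alcohol (free O16–H)
Conditions: Bu4NF, THF, 50 °C
Reagents that add atoms: none
Why: Fluoride-mediated desilylation frees the tertiary allylic alcohol that is needed to direct the next step.

Step 8
Reactants: 10 tertiary allylic alcohol
Product: 11 epoxy alcohol with the C17–C24 oxirane on the top face (syn to O16–H)
Conditions: VO(acac)2 (cat.), t-BuOOH, CH2Cl2, 0 → 25 °C
Reagents that add atoms: tert-butyl hydroperoxide, CC(C)(C)OO
Why: Vanadium-catalysed hydroxyl-directed epoxidation of the allylic alcohol should deliver oxygen to C17=C24 syn to O16–H, which is also the convex top face, so that the oxygen on C24 (the future O25) is fixed on the top face.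

Step 9
Reactants: 11 epoxy alcohol ketal
Product: 12 cis-fused triol ketone (O16 and O25 top, O19 bottom, C20 ketone)
Conditions: HClO4 (cat.), THF/H2O, 0 → 25 °C
Reagents that add atoms: water, O
Why: Acid-catalysed epoxide hydrolysis should open the oxirane at the tertiary carbon C17 with inversion (Markovnikov, trans-diaxial opening), placing O19 on the bottom face trans to O25 and O16, while the dioxolane is hydrolysed in the same operation.

Step 10
Reactants: 12 triol ketone
Product: 13 tris(triethylsilyl) ether of 12
Conditions: TESOTf (excess), 2,6-lutidine, CH2Cl2, −40 → 25 °C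
Reagents that add atoms: triethylsilyl triflate, CC[Si](CC)(CC)OS(=O)(=O)C(F)(F)F
Why: Exhaustive silylation with the silyl triflate protects the secondary and both tertiary hydroxyls, so that the hydroxyl introduced next is the only free one.

Step 11
Reactants: 13 tris-silyl ether ketone
Product: 15 tertiary α-ketol (C12–OH on the top face, cis-fused, C20 ketone), via C12 hydroperoxide 14 (not isolated)
Conditions: KOtBu, O2, P(OEt)3, THF/t-BuOH, −20 °C; AcOH
Reagents that add atoms: dioxygen, O=O
Why: Enolate autoxidation with in situ phosphite reduction of the hydroperoxide (α-hydroxylation at the more substituted α-carbon through the equilibrating thermodynamic enolate) should oxygenate C12 from the convex top face, re-forming the cis ring fusion with O11 cis to H23.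

Step 12
Reactants: 16 meso-2,4-dimethylglutaric anhydride
Product: 17 (2S,4R)-5-methoxy-2,4-dimethyl-5-oxopentanoic acid
Conditions: MeOH, (DHQ)2AQN or (DHQD)2AQN (cat.; the pseudoenantiomer that delivers 17), Et2O, −40 °C
Reagents that add atoms: methanol, CO
Why: Cinchona-alkaloid-catalysed desymmetrising methanolysis of the meso anhydride differentiates the enantiotopic carbonyl groups and so fixes the absolute configuration of C2 and C4 in one step.

Step 13
Reactants: 17 hemiester; 18 Meldrum's acid
Product: 19 acyl Meldrum's acid (enol form)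
Conditions: DCC, DMAP, CH2Cl2, 0 → 25 °C
Reagents that add atoms: none
Why: Carbodiimide-mediated C-acylation of Meldrum's acid should give the acyl Meldrum's acid, a storable acylketene precursor, without touching the α-stereocentre C4.

Step 14
Reactants: 15 tertiary α-ketol; 19 acyl Meldrum's acid
Product: 22 tricyclic 3-acylbutenolide methyl ester, via acylketene 20 (not isolated), via β-keto ester 21 (not isolated)
Conditions: toluene, 100 °C; then piperidinium acetate (cat.), 4 Å molecular sieves, 60 °C
Reagents that add atoms: none
Why: Thermolysis of the acyl Meldrum's acid releases acetone and CO2 to give an acylketene that should acylate even the hindered tertiary O11–H, and amine-catalysed intramolecular Knoevenagel condensation of the β-keto ester (C8) onto the neighbouring ketone C20 then closes the butenolide.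

Step 15
Reactants: 22 tricyclic 3-acylbutenolide methyl ester
Product: 23 cyclooctanedione-fused butenolide (tris-silyl ether)
Conditions: KOtBu (2.5 equiv), THF (0.01 M), −20 → 20 °C; AcOH
Reagents that add atoms: none
Why: Proposed new method: KOtBu removes a C21 proton of the 3-acylbutenolide (γ to the lactone carbonyl C9 and to the C6 ketone through C8=C20), and the extended dienolate attacks the C26 methyl ester through C21 with loss of methoxide, the product being drained as its doubly stabilised C21 enolate, the usual driving force of a Dieckmann condensation. The closest known reactions are the Dieckmann condensation itself and γ-selective vinylogous aldol and acylation reactions of butenolide-derived dienolates; an eight-membered ring has not been closed in this way. The cyclooctane (C2, C3, C4, C6, C8, C20, C21, C26) closes in an 8-(enolendo)-exo-trig addition to the ester carbonyl. The new stereocentre C21 is set by protonation of the product enolate on acidic quench and stays under thermodynamic control, C26 settling on the face that the fused rings leave open. The step needs γ- over α-acylation and ring closure over intermolecular condensation: attack through C8 would give a six-membered triketone with no acidic proton that reverts by retro-Claisen cleavage, the cis arrangement of C21 and the acyl chain across C8=C20 holds nucleophile and ester close, and dilution suppresses dimerisation.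

Step 16
Reactants: 23 cyclooctanedione-fused butenolide
Product: 25 CNP0073203.1, via desilylated triol 24 (not isolated)
Conditions: HF·pyridine, THF/pyridine, 0 → 25 °C; then Et3N (cat.), CH2Cl2, 25 °C
Reagents that add atoms: none
Why: Fluoride cleaves the three silyl ethers, and the freed O19–H, held under C20 by the cis ring fusion, should add to the β-carbon C20 of the alkylidene β-dicarbonyl unit in a 6-exo-trig oxa-Michael addition that closes the 2-oxabicyclo[2.2.2]octane, sets C20 (only the bottom face is within reach) and leaves the C6 enol of the target.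

**Compound list**

1 | 3-methylbut-3-en-2-one | CC(=O)C(C)=C | starting material
2 | 3-methyl-2-[(triisopropylsilyl)oxy]buta-1,3-diene | C=C(O[Si](C(C)C)(C(C)C)C(C)C)C(C)=C | intermediate
3 | cyclopent-2-en-1-one | O=C1C=CCC1 | starting material
4 | (3aS,7aR)-6-methyl-5-[(triisopropylsilyl)oxy]-2,3,3a,4,7,7a-hexahydro-1H-inden-1-one | O=C1CC[C@@H]2[C@H]1CC(C)=C(O[Si](C(C)C)(C(C)C)C(C)C)C2 | intermediate
5 | top-face 5,6-epoxide of 4 (silyloxy epoxide) | O=C1CC[C@@H]2[C@H]1C[C@@]3(C)O[C@@]3(O[Si](C(C)C)(C(C)C)C(C)C)C2 | intermediate
6 | cis-fused 6-methyl-6-[(triisopropylsilyl)oxy]hexahydroindane-1,5-dione, O16 on the top face | O=C1CC[C@@H]2[C@H]1C[C@@](C)(O[Si](C(C)C)(C(C)C)C(C)C)C(=O)C2 | intermediate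
7 | C20 ethylene ketal of 6 | O1CCOC12CC[C@@H]3[C@H]2C[C@@](C)(O[Si](C(C)C)(C(C)C)C(C)C)C(=O)C3 | intermediate
8 | C17 enol triflate of 7 (C17=C24) | O1CCOC12CC[C@@H]3[C@H]2C[C@@](C)(O[Si](C(C)C)(C(C)C)C(C)C)C(OS(=O)(=O)C(F)(F)F)=C3 | intermediate
9 | C17-methyl alkene (C17=C24), O16 silyl ether, C20 ketal | O1CCOC12CC[C@@H]3[C@H]2C[C@@](C)(O[Si](C(C)C)(C(C)C)C(C)C)C(C)=C3 | intermediate
10 | tertiary allylic alcohol (free O16–H), C20 ketal | O1CCOC12CC[C@@H]3[C@H]2C[C@@](C)(O)C(C)=C3 | intermediate
11 | top-face C17–C24 epoxy alcohol, C20 ketal | O1CCOC12CC[C@@H]3[C@H]2C[C@@](C)(O)[C@@]4(C)O[C@H]43 | intermediate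
12 | cis-fused triol ketone (O16, O25 top; O19 bottom) | O=C1CC[C@@H]2[C@H]1C[C@@](C)(O)[C@](C)(O)[C@H]2O | intermediate
13 | tris(triethylsilyl) ether of 12 | O=C1CC[C@@H]2[C@H]1C[C@@](C)(O[Si](CC)(CC)CC)[C@](C)(O[Si](CC)(CC)CC)[C@H]2O[Si](CC)(CC)CC | intermediate
14 | C12 hydroperoxide of 13 | O=C1CC[C@@H]2[C@@]1(OO)C[C@@](C)(O[Si](CC)(CC)CC)[C@](C)(O[Si](CC)(CC)CC)[C@H]2O[Si](CC)(CC)CC | intermediate
15 | tertiary α-ketol (C12–OH top, C20 ketone), tris-silyl ether | O=C1CC[C@@H]2[C@@]1(O)C[C@@](C)(O[Si](CC)(CC)CC)[C@](C)(O[Si](CC)(CC)CC)[C@H]2O[Si](CC)(CC)CC | intermediate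
16 | meso-2,4-dimethylglutaric anhydride | C[C@H]1C[C@@H](C)C(=O)OC1=O | starting material
17 | (2S,4R)-5-methoxy-2,4-dimethyl-5-oxopentanoic acid | COC(=O)[C@H](C)C[C@H](C)C(=O)O | intermediate
18 | Meldrum's acid | CC1(C)OC(=O)CC(=O)O1 | starting material
19 | acyl Meldrum's acid from 17 (enol form) | COC(=O)[C@H](C)C[C@H](C)C(O)=C1C(=O)OC(C)(C)OC1=O | intermediate
20 | acylketene | COC(=O)[C@H](C)C[C@H](C)C(=O)C=C=O | intermediate
21 | β-keto ester of 15 at O11 | O=C1CC[C@@H]2[C@@]1(OC(=O)CC(=O)[C@@H](C)C[C@@H](C)C(=O)OC)C[C@@](C)(O[Si](CC)(CC)CC)[C@](C)(O[Si](CC)(CC)CC)[C@H]2O[Si](CC)(CC)CC | intermediate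
22 | tricyclic 3-acylbutenolide methyl ester (C8=C20), tris-silyl ether | COC(=O)[C@H](C)C[C@H](C)C(=O)C1=C2CC[C@@H]3[C@@]2(OC1=O)C[C@@](C)(O[Si](CC)(CC)CC)[C@](C)(O[Si](CC)(CC)CC)[C@H]3O[Si](CC)(CC)CC | intermediate
23 | cyclooctanedione-fused butenolide, tris-silyl ether | C[C@@H]1C[C@H](C)C(=O)C2=C3[C@@H](C[C@@H]4[C@@]3(OC2=O)C[C@@](C)(O[Si](CC)(CC)CC)[C@](C)(O[Si](CC)(CC)CC)[C@H]4O[Si](CC)(CC)CC)C1=O | intermediate
24 | desilylated triol of 23 | C[C@@H]1C[C@H](C)C(=O)C2=C3[C@@H](C[C@@H]4[C@@]3(OC2=O)C[C@@](C)(O)[C@](C)(O)[C@H]4O)C1=O | intermediate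
25 | CNP0073203.1 | C[C@@H]1C[C@H](C)/C(O)=C2/C(=O)O[C@]34C[C@@](C)(O)[C@]5(C)O[C@]23[C@@H](C[C@H]4[C@@H]5O)C1=O | target

**Step count and risks**

Total step count: 16. Longest linear sequence: 14 steps (steps 1–11, 14, 15, 16).

Steps most likely to fail:

1. Step 15. The ring closure may lose to intermolecular Claisen condensation, to α-acylation followed by retro-Claisen loss of the acyl chain, or to alkoxide opening of the butenolide; strain in the eight-membered ring may also keep the equilibrium on the side of the open ester. The fallback uses known chemistry, sets out from 16 and 15 and comes back at 23. Catalytic asymmetric thiolysis of 16 with ethanethiol (bifunctional cinchona thiourea catalyst) would give the hemi-thioester F1. As in steps 13 and 14, F1 would be converted into the thioester acyl Meldrum's acid F2 and, with 15, into the thioester butenolide F3. Fukuyama reduction (Et3SiH, Pd/C, acetone) would give the aldehyde butenolide F4. A γ-selective intramolecular vinylogous aldol addition (LiN(SiMe3)2, THF, −78 °C) would close the ring to the C26 carbinol F5, and Dess–Martin oxidation would then give 23.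

2. Step 9. The acid-promoted opening may take place at C24 instead of C17, may lose stereochemical integrity through a free tertiary cation, or may divert into a semipinacol shift triggered by the free C14 hydroxyl. The fallback sets out from 9 and comes back at 12. Epoxidation of the silyl ether 9 with mCPBA on the face opposite to the bulky silyloxy group would give the bottom-face epoxide F6. SN2 opening at the secondary carbon C24 by hydroxide from the top face (KOH, DMSO/H2O, 100 °C) would give the silyl ether diol F7, with O25 on top and O19 on the bottom. Aqueous HF in MeCN would then remove the silyl ether and the dioxolane to give 12.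

3. Step 11. Enolisation may go toward C21, the hydroperoxide may fragment with C–C cleavage, or oxygen may be delivered to the concave face. The fallback sets out from 13 and comes back at 15. Equilibrating silylation (Me3SiI, HN(SiMe3)2, CH2Cl2, −20 → 25 °C) would give the isolable tetrasubstituted trimethylsilyl enol ether F8, so that the regiochemistry is fixed before oxidation. Rubottom oxidation with dimethyldioxirane in acetone would give the α-trimethylsilyloxy ketone F9, and K2CO3 in MeOH at 0 °C would free 15.

**Further compounds**

F1 | step 15 | (2S,4R)-5-(ethylsulfanyl)-2,4-dimethyl-5-oxopentanoic acid (hemi-thioester) | CCSC(=O)[C@H](C)C[C@H](C)C(=O)O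
F2 | step 15 | thioester acyl Meldrum's acid | CCSC(=O)[C@H](C)C[C@H](C)C(O)=C1C(=O)OC(C)(C)OC1=O
F3 | step 15 | thioester butenolide | CCSC(=O)[C@H](C)C[C@H](C)C(=O)C1=C2CC[C@@H]3[C@@]2(OC1=O)C[C@@](C)(O[Si](CC)(CC)CC)[C@](C)(O[Si](CC)(CC)CC)[C@H]3O[Si](CC)(CC)CC
F4 | step 15 | aldehyde butenolide | O=C[C@H](C)C[C@H](C)C(=O)C1=C2CC[C@@H]3[C@@]2(OC1=O)C[C@@](C)(O[Si](CC)(CC)CC)[C@](C)(O[Si](CC)(CC)CC)[C@H]3O[Si](CC)(CC)CC
F5 | step 15 | C26 carbinol (eight-membered aldol product, C26 epimers) | C[C@@H]1C[C@H](C)C(=O)C2=C3[C@@H](C[C@@H]4[C@@]3(OC2=O)C[C@@](C)(O[Si](CC)(CC)CC)[C@](C)(O[Si](CC)(CC)CC)[C@H]4O[Si](CC)(CC)CC)C1O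
F6 | step 9 | bottom-face C17–C24 epoxide of 9 | O1CCOC12CC[C@@H]3[C@H]2C[C@@](C)(O[Si](C(C)C)(C(C)C)C(C)C)[C@]4(C)O[C@@H]43
F7 | step 9 | silyl ether diol (O19 bottom, O25 top), C20 ketal | O1CCOC12CC[C@@H]3[C@H]2C[C@@](C)(O[Si](C(C)C)(C(C)C)C(C)C)[C@](C)(O)[C@H]3O
F8 | step 11 | trimethylsilyl enol ether of 13 (C12=C20) | C[Si](C)(C)OC1=C2C[C@@](C)(O[Si](CC)(CC)CC)[C@](C)(O[Si](CC)(CC)CC)[C@@H](O[Si](CC)(CC)CC)[C@@H]2CC1
F9 | step 11 | α-trimethylsilyloxy ketone (C12–OSiMe3 on the top face) | O=C1CC[C@@H]2[C@@]1(O[Si](C)(C)C)C[C@@](C)(O[Si](CC)(CC)CC)[C@](C)(O[Si](CC)(CC)CC)[C@H]2O[Si](CC)(CC)CC
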